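**Plan**

1. Retrosynthetic cuts, in order: the C8 tiglate ester and the C11=C13 methylene (kept as a thiophenol adduct); the C9–C10 bond of the ten-membered ring; the furanone O–C3 and C3–C4 bonds (hydroxy-ynone, Sonogashira); the C8/C9 epoxide and the C7–C8 bond (Barbier); the butenolide C7=C11 bond (ring-closing metathesis).
2. Enabling feature: C10 is the ketone α-carbon of the 2-methyl-3(2H)-furanone ring (O, C3, C2, C1, C10), so its conjugate base is an aromatic furan-3-olate that is nucleophilic at C10. C9 is a CH2 next to the oxygenated C8, i.e. the terminal carbon of a C8–C9 epoxide. Intramolecular opening of that epoxide closes the carbocycle, creates the quaternary C10 and unveils the C8 hydroxyl in one event.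
3. Forward ring order: butenolide (metathesis), then α-methylene-γ-lactone (Barbier), oxirane, furanone (oxa-Michael), and finally the ten-membered carbocycle with its nine-membered oxygen bridge (key step); tiglate and methylene release follow.
4. Stereochemistry: C6 from a lipase resolution; C7 by addition anti to the C6 substituent; C8 by the closed Barbier transition state followed by inversion in the epoxide closure; C10 by substrate control in the ring closure; the Z-C4=C5 bond from hydroxyl-directed trans-hydroalumination/iodination; the tiglate E-olefin from tigloyl chloride.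

Key step: step 14

Remark 1: positions are given in germacrane numbering (C1–C15; lactone carbonyl C12, exocyclic methylene C13); "atripliciolide" denotes the free C8 alcohol of the target. CIP descriptors change along the route only where substituent priorities change.
Remark 2: the configurations at C10 in 16–22 and at C11 in 15–27 are inconsequential (C10 is planarised in step 14, C11 becomes sp2 in step 16); C11 is left undefined.
Assumption: 1, 2, 7, 10, 16, 17 and 25 are taken as commercial.

**Step 1**
Reactants: 1 acrolein; 2 1-propynylmagnesium bromide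
Product: 3 (±)-hex-1-en-4-yn-3-ol
Conditions: THF, −78 → 0 °C; sat. aq NH4Cl
Reagents that add atoms: none
Why: 1,2-addition of an alkynyl Grignard reagent to the aldehyde of an enal at low temperature; the carbinol center is racemic and is resolved in step 3.

**Step 2**
Reactants: 3 (±)-hex-1-en-4-yn-3-ol
Product: 5 (±)-(Z)-5-iodohexa-1,4-dien-3-ol, via cyclic sodium vinylalanate 4 (not isolated)
Conditions: NaAlH2(OCH2CH2OCH3)2, THF, 0 °C → rt; then I2, −78 → 0 °C; aq Rochelle salt
Reagents that add atoms: iodine, II
Why: hydroxyl-directed trans-hydroalumination of a propargylic alcohol puts aluminium on the distal alkyne carbon in a five-membered alanate, and iodinolysis with retention gives the Z-iodoalkene (iodine cis to the carbinol carbon), the isolated vinyl group being inert.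

**Step 3**
Reactants: 5 (±)-(Z)-5-iodohexa-1,4-dien-3-ol
Product: 6 (S,Z)-5-iodohexa-1,4-dien-3-ol
Conditions: Burkholderia cepacia lipase, vinyl acetate, hexane, rt, stopped slightly past half conversion
Reagents that add atoms: none
Why: enzymatic kinetic resolution of a secondary allylic alcohol by irreversible transesterification; the empirical size rule for lipases (large iodopropenyl, small vinyl) predicts acetylation of the R enantiomer, leaving the S alcohol.

**Step 4**
Reactants: 6 (S,Z)-5-iodohexa-1,4-dien-3-ol; 7 2-(bromomethyl)acrylic acid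
Product: 8 (S,Z)-5-iodohexa-1,4-dien-3-yl 2-(bromomethyl)acrylate
Conditions: DCC, DMAP (5 mol%), CH2Cl2, 0 °C
Reagents that add atoms: none
Why: Steglich esterification under mild, non-basic conditions that leave the allylic bromide and the carbinol stereocenter untouched.

**Step 5**
Reactants: 8 (S,Z)-5-iodohexa-1,4-dien-3-yl 2-(bromomethyl)acrylate
Product: 9 (S)-3-(bromomethyl)-5-[(Z)-2-iodoprop-1-en-1-yl]furan-2(5H)-one
Conditions: second-generation Grubbs catalyst RuCl2(=CHPh)(H2IMes)(PCy3) (5 mol%), toluene, 80 °C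
Reagents that add atoms: none
Why: ring-closing metathesis between the terminal vinyl group and the 1,1-disubstituted acrylate gives the α-substituted butenolide with loss of ethene, while the trisubstituted iodoalkene does not engage.

**Step 6**
Reactants: 9 (S)-3-(bromomethyl)-5-[(Z)-2-iodoprop-1-en-1-yl]furan-2(5H)-one; 10 (tert-butyldimethylsilyloxy)acetaldehyde
Product: 12 (4R,5S)-4-[(1R)-2-(tert-butyldimethylsilyloxy)-1-hydroxyethyl]-5-[(Z)-2-iodoprop-1-en-1-yl]-3-methylideneoxolan-2-one, via allylzinc bromide 11 (not isolated)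
Conditions: Zn dust, THF/sat. aq NH4Cl, 0 °C → rt
Reagents that add atoms: none
Why: Barbier allylation in which the 2-carbonyl-allylzinc reacts at its γ-carbon C7 through a chair Zimmerman–Traxler transition state; attack anti to the C6 substituent sets the trans-lactone, and the ring-locked E-type allyl geometry should give 7,8-anti topicity, i.e. C8 opposite to the target, as needed for the invertive epoxide closure of step 8.

**Step 7**
Reactants: 12 (the Barbier adduct)
Product: 13 (4S,5S)-4-[(1R)-2-(tert-butyldimethylsilyloxy)-1-(methanesulfonyloxy)ethyl]-5-[(Z)-2-iodoprop-1-en-1-yl]-3-methylideneoxolan-2-one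
Conditions: MsCl, Et3N, CH2Cl2, 0 °C
Reagents that add atoms: methanesulfonyl chloride, CS(=O)(=O)Cl
Why: mesylation turns O8 into a leaving group without touching the C8 stereocenter.

**Step 8**
Reactants: 13 (the C8 mesylate)
Product: 14 (4S,5S)-5-[(Z)-2-iodoprop-1-en-1-yl]-3-methylidene-4-[(2S)-oxiran-2-yl]oxolan-2-one
Conditions: TBAF (1.1 equiv), THF, 0 °C
Reagents that add atoms: none
Why: fluoride cleaves the primary silyl ether and the C9 alkoxide displaces the C8 mesylate in an intramolecular Williamson (3-exo-tet) closure with inversion, giving the epoxide with C8 configured as in the target.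

**Step 9**
Reactants: 14 (the epoxy α-methylene lactone)
Product: 15 (4S,5S)-5-[(Z)-2-iodoprop-1-en-1-yl]-4-[(2S)-oxiran-2-yl]-3-[(phenylsulfanyl)methyl]oxolan-2-one (C3 epimers)
Conditions: PhSH (1.05 equiv), Et3N (0.1 equiv), CH2Cl2, 0 °C
Reagents that add atoms: thiophenol, Sc1ccccc1
Why: base-catalysed thia-Michael addition to the α-methylene lactone should be much faster than thiolate opening of the epoxide, and it stores the C11=C13 unit so that amines, fluoride and the enolate of step 14 cannot add to it.

**Step 10**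
Reactants: 16 (S)-2-(tert-butyldimethylsilyloxy)propanal; 17 ethynylmagnesium bromide
Product: 18 (4S)-4-(tert-butyldimethylsilyloxy)pent-1-yn-3-ol (C3 epimers)
Conditions: THF, −78 → 0 °C; sat. aq NH4Cl
Reagents that add atoms: none
Why: Grignard addition of an acetylide to an α-silyloxy aldehyde; the new carbinol is oxidised in step 12, so its configuration does not matter.

**Step 11**
Reactants: 15 (the vinyl iodide); 18 (the alkynol)
Product: 19 (4S,5R)-5-[(1Z,6S)-6-(tert-butyldimethylsilyloxy)-5-hydroxy-2-methylhept-1-en-3-yn-1-yl]-4-[(2S)-oxiran-2-yl]-3-[(phenylsulfanyl)methyl]oxolan-2-one (carbinol epimers)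
Conditions: Pd(PPh3)2Cl2 (5 mol%), CuI (10 mol%), Et3N, THF, rt
Reagents that add atoms: none
Why: Sonogashira coupling (oxidative addition of the vinyl iodide to zerovalent palladium, copper acetylide transmetalation, reductive elimination) keeps the Z-olefin geometry and tolerates epoxide, lactone, sulfide and free hydroxyl.

**Step 12**
Reactants: 19 (the enyne carbinol)
Product: 20 (4S,5R)-5-[(1Z,6S)-6-(tert-butyldimethylsilyloxy)-2-methyl-5-oxohept-1-en-3-yn-1-yl]-4-[(2S)-oxiran-2-yl]-3-[(phenylsulfanyl)methyl]oxolan-2-one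
Conditions: activated MnO2 (excess), CH2Cl2, rt
Reagents that add atoms: none
Why: MnO2 oxidises only the propargylic alcohol, giving the conjugated ynone and leaving the sulfide and epoxide alone.

**Step 13**
Reactants: 20 (the silyloxy ynone)
Product: 22 (4S,5R)-5-{(Z)-2-[(5S)-5-methyl-4-oxo-4,5-dihydrofuran-2-yl]prop-1-en-1-yl}-4-[(2S)-oxiran-2-yl]-3-[(phenylsulfanyl)methyl]oxolan-2-one, via hydroxy ynone 21 (not isolated)
Conditions: TBAF, AcOH (1:1), THF, 0 °C → rt
Reagents that add atoms: none
Why: buffered fluoride removes the secondary silyl ether and the freed C10 hydroxyl adds to the ynone β-carbon C3 (5-endo-dig oxa-Michael addition), the standard route from α′-hydroxy ynones to 3(2H)-furanones, while the buffer spares the epoxide and the furanone C–H.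

**Step 14**
Reactants: 22 (the furanone epoxide)
Product: 24 13-(phenylsulfanyl)-11,13-dihydroatripliciolide (6R,7R,8R,10R; free C8 alcohol), via potassium furan-3-olate 23 (not isolated)
Conditions: KOt-Bu (0.3 equiv), t-BuOH/THF (1:3), 40 °C, 22 added by syringe pump to 0.002 M; AcOH quench
Reagents that add atoms: none
Why: Proposed new method: tert-butoxide reversibly removes the C10 proton of the 2-methyl-3(2H)-furanone (the most acidic C–H, because the conjugate base 23 is an aromatic furan-3-olate), C10 of 23 attacks the terminal epoxide carbon C9 in an SN2 opening, and the C8 alkoxide is protonated by solvent or by unreacted 22, so that the base turns over. The closest known reactions are the C2-alkylation of 2-methyl-3(2H)-furanone enolates with primary electrophiles and base-mediated intramolecular ketone-enolate/epoxide cyclisations in KOt-Bu/t-BuOH, which have not been combined for a medium ring. The closure is 10-exo-tet for the carbocycle (C1–C10) and at the same time 9-exo-tet for the oxygen-bridged ring (O, C3–C10); both are helped by the three rigid units already in the chain (furan, Z-olefin, trans-lactone). C10 is the only new stereocenter and is under substrate control: the six-atom tether C4–C9, anchored by C6 and C7 of the trans-lactone, must reach the Re face of C10 of the planar furanolate to give 10R, which is expected but not secured, while C8 keeps the epoxide configuration. The step needs C- over O-alkylation (favoured by the hydrogen-bonded, potassium-paired enolate oxygen in t-BuOH and by regeneration of the vinylogous ester), attack at primary C9 and not at secondary C8, no conjugate addition to the lactone (the α-methylene group is stored as the thiophenol adduct, which the protic, substoichiometric-base medium keeps on the adduct side), and monomer over oligomer (slow addition at high dilution).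

**Step 15**
Reactants: 24 (the macrocyclic C8 alcohol); 25 tigloyl chloride
Product: 26 13-(phenylsulfanyl)-11,13-dihydroatripliciolide 8-O-tiglate
Conditions: Et3N, DMAP, CH2Cl2, 0 °C → rt
Reagents that add atoms: none
Why: DMAP-catalysed acylation of the secondary C8 alcohol with the acid chloride touches no stereocenter and brings in the E-olefin of the tiglate from 25.

**Step 16**
Reactants: 26 (the sulfide tiglate)
Product: 28 atripliciolide tiglate, via sulfoxide 27 (not isolated)
Conditions: mCPBA (1.0 equiv), CH2Cl2, −78 °C; aq NaHCO3 wash; toluene, 90 °C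
Reagents that add atoms: none
Why: chemoselective sulfide oxidation at low temperature followed by thermal syn-elimination of the β-sulfinyl lactone (sulfoxide elimination), whose only β-hydrogen is H-11, regenerates the exocyclic C11=C13 olefin.

**Compound list**

1 | acrolein | C=CC=O | starting material
2 | 1-propynylmagnesium bromide | CC#C[Mg]Br | starting material
3 | (±)-hex-1-en-4-yn-3-ol | C=CC(O)C#CC | intermediate
4 | cyclic sodium vinylalanate (sodium 2,2-bis(2-methoxyethoxy)-3-methyl-5-vinyl-2,5-dihydro-1,2-oxaluminol-2-uide) | C=CC1C=C(C)[Al-](OCCOC)(OCCOC)O1.[Na+] | intermediate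
5 | (±)-(Z)-5-iodohexa-1,4-dien-3-ol | C=CC(O)/C=C(/C)I | intermediate
6 | (S,Z)-5-iodohexa-1,4-dien-3-ol | C=C[C@H](O)/C=C(/C)I | intermediate
7 | 2-(bromomethyl)acrylic acid | C=C(CBr)C(=O)O | starting material
8 | (S,Z)-5-iodohexa-1,4-dien-3-yl 2-(bromomethyl)acrylate | C=C(CBr)C(=O)O[C@@H](C=C)/C=C(/C)I | intermediate
9 | (S)-3-(bromomethyl)-5-[(Z)-2-iodoprop-1-en-1-yl]furan-2(5H)-one | O=C1O[C@H](/C=C(/C)I)C=C1CBr | intermediate
10 | (tert-butyldimethylsilyloxy)acetaldehyde | O=CCO[Si](C)(C)C(C)(C)C | starting material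
11 | allylzinc bromide derived from 9 | O=C1O[C@H](/C=C(/C)I)C=C1C[Zn]Br | intermediate
12 | (4R,5S)-4-[(1R)-2-(tert-butyldimethylsilyloxy)-1-hydroxyethyl]-5-[(Z)-2-iodoprop-1-en-1-yl]-3-methylideneoxolan-2-one | C=C1C(=O)O[C@H](/C=C(/C)I)[C@H]1[C@@H](O)CO[Si](C)(C)C(C)(C)C | intermediate
13 | (4S,5S)-4-[(1R)-2-(tert-butyldimethylsilyloxy)-1-(methanesulfonyloxy)ethyl]-5-[(Z)-2-iodoprop-1-en-1-yl]-3-methylideneoxolan-2-one | C=C1C(=O)O[C@H](/C=C(/C)I)[C@H]1[C@@H](OS(C)(=O)=O)CO[Si](C)(C)C(C)(C)C | intermediate
14 | (4S,5S)-5-[(Z)-2-iodoprop-1-en-1-yl]-3-methylidene-4-[(2S)-oxiran-2-yl]oxolan-2-one | C=C1C(=O)O[C@H](/C=C(/C)I)[C@H]1[C@H]2CO2 | intermediate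
15 | (4S,5S)-5-[(Z)-2-iodoprop-1-en-1-yl]-4-[(2S)-oxiran-2-yl]-3-[(phenylsulfanyl)methyl]oxolan-2-one (C3 epimers) | c1ccccc1SCC1C(=O)O[C@H](/C=C(/C)I)[C@H]1[C@H]2CO2 | intermediate
16 | (S)-2-(tert-butyldimethylsilyloxy)propanal | C[C@H](O[Si](C)(C)C(C)(C)C)C=O | starting material
17 | ethynylmagnesium bromide | C#C[Mg]Br | starting material
18 | (4S)-4-(tert-butyldimethylsilyloxy)pent-1-yn-3-ol (C3 epimers) | C#CC(O)[C@H](C)O[Si](C)(C)C(C)(C)C | intermediate
19 | (4S,5R)-5-[(1Z,6S)-6-(tert-butyldimethylsilyloxy)-5-hydroxy-2-methylhept-1-en-3-yn-1-yl]-4-[(2S)-oxiran-2-yl]-3-[(phenylsulfanyl)methyl]oxolan-2-one | c1ccccc1SCC1C(=O)O[C@H](/C=C(/C)C#CC(O)[C@H](C)O[Si](C)(C)C(C)(C)C)[C@H]1[C@H]2CO2 | intermediate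
20 | (4S,5R)-5-[(1Z,6S)-6-(tert-butyldimethylsilyloxy)-2-methyl-5-oxohept-1-en-3-yn-1-yl]-4-[(2S)-oxiran-2-yl]-3-[(phenylsulfanyl)methyl]oxolan-2-one | c1ccccc1SCC1C(=O)O[C@H](/C=C(/C)C#CC(=O)[C@H](C)O[Si](C)(C)C(C)(C)C)[C@H]1[C@H]2CO2 | intermediate
21 | (4S,5R)-5-[(1Z,6S)-6-hydroxy-2-methyl-5-oxohept-1-en-3-yn-1-yl]-4-[(2S)-oxiran-2-yl]-3-[(phenylsulfanyl)methyl]oxolan-2-one | c1ccccc1SCC1C(=O)O[C@H](/C=C(/C)C#CC(=O)[C@H](C)O)[C@H]1[C@H]2CO2 | intermediate
22 | (4S,5R)-5-{(Z)-2-[(5S)-5-methyl-4-oxo-4,5-dihydrofuran-2-yl]prop-1-en-1-yl}-4-[(2S)-oxiran-2-yl]-3-[(phenylsulfanyl)methyl]oxolan-2-one | c1ccccc1SCC1C(=O)O[C@H](/C=C(/C)C3=CC(=O)[C@H](C)O3)[C@H]1[C@H]2CO2 | intermediate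
23 | potassium furan-3-olate of 22 | c1ccccc1SCC1C(=O)O[C@H](/C=C(/C)c3cc([O-])c(C)o3)[C@H]1[C@H]2CO2.[K+] | intermediate
24 | 13-(phenylsulfanyl)-11,13-dihydroatripliciolide (6R,7R,8R,10R; C8 alcohol) | c1ccccc1SCC1C(=O)O[C@@H]2/C=C(/C)C3=CC(=O)[C@@](C)(C[C@@H](O)[C@@H]12)O3 | intermediate
25 | tigloyl chloride ((E)-2-methylbut-2-enoyl chloride) | C/C=C(\C)C(=O)Cl | starting material
26 | 13-(phenylsulfanyl)-11,13-dihydroatripliciolide 8-O-tiglate | c1ccccc1SCC1C(=O)O[C@@H]2/C=C(/C)C3=CC(=O)[C@@](C)(C[C@@H](OC(=O)/C(C)=C/C)[C@@H]12)O3 | intermediate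
27 | S-oxide of 26 (sulfoxide; sulfur epimers) | O=S(CC1C(=O)O[C@@H]2/C=C(/C)C3=CC(=O)[C@@](C)(C[C@@H](OC(=O)/C(C)=C/C)[C@@H]12)O3)c1ccccc1 | intermediate
28 | atripliciolide tiglate (6R,7R,8R,10R) | C=C1C(=O)O[C@@H]2/C=C(/C)C3=CC(=O)[C@@](C)(C[C@@H](OC(=O)/C(C)=C/C)[C@@H]12)O3 | target

**Count and risks**

Total steps: 16. Longest linear sequence: 15 (steps 1–9 and 11–16, from acrolein).

Steps most likely to fail:

1. Step 14 (the proposed new method). The epoxide opening by the stabilised furanolate may be too slow for a strained medium ring, so that oligomerisation, O-alkylation, base-induced translactonisation of the product alkoxide or approach to the wrong face of C10 takes over. The fallback sets out from 22 and comes back at 24, replacing the epoxide opening by a halide alkylation of the kind known for 2-methyl-3(2H)-furanone enolates. The epoxide is opened at C9 with LiI/AcOH (THF, 0 °C) to (4R,5R)-4-[(1S)-1-hydroxy-2-iodoethyl]-5-{(Z)-2-[(5S)-5-methyl-4-oxo-4,5-dihydrofuran-2-yl]prop-1-en-1-yl}-3-[(phenylsulfanyl)methyl]oxolan-2-one F1. The alcohol is silylated (Et3SiCl, imidazole, DMF) to the triethylsilyl ether of the iodohydrin F2. The potassium enolate (KN(SiMe3)2, THF/DMPU, −78 → 0 °C, high dilution) is C-alkylated by the primary iodide to the 8-O-triethylsilyl ether of 24 F3. HF·pyridine (THF, 0 °C) then returns 24.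

2. Step 6. The allylzinc addition may show poor topicity at C8 (open versus closed transition states), compete by α-attack, or the adduct may translactonise. The fallback sets out from crude 12 (both C8 epimers) and comes back at 12, setting C8 by reagent control instead of by the allylation. Dess–Martin oxidation (CH2Cl2, 0 °C) gives (4S,5S)-4-[(tert-butyldimethylsilyloxy)acetyl]-5-[(Z)-2-iodoprop-1-en-1-yl]-3-methylideneoxolan-2-one F4. Reduction with BH3·SMe2 and the CBS oxazaborolidine enantiomer matched to the required configuration (the R catalyst, if the ring carbon acts as the large group) returns 12 as a single C8 epimer.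

3. Step 16. Thermal sulfoxide elimination may be accompanied by degradation or olefin isomerisation of the heat-sensitive macrocycle, or by re-addition of the sulfenic acid. The fallback sets out from 26 and comes back at 28, using an E1cB release at low temperature instead. Oxidation with mCPBA (2.2 equiv, CH2Cl2, 0 °C) gives the 13-(phenylsulfonyl)-11,13-dihydroatripliciolide 8-O-tiglate F5, and DBU (CH2Cl2, 0 °C) eliminates benzenesulfinate to give 28.

**Further compounds**

F1 | step 14 | (4R,5R)-4-[(1S)-1-hydroxy-2-iodoethyl]-5-{(Z)-2-[(5S)-5-methyl-4-oxo-4,5-dihydrofuran-2-yl]prop-1-en-1-yl}-3-[(phenylsulfanyl)methyl]oxolan-2-one | c1ccccc1SCC1C(=O)O[C@H](/C=C(/C)C3=CC(=O)[C@H](C)O3)[C@H]1[C@H](O)CI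
F2 | step 14 | (4S,5R)-4-[(1S)-2-iodo-1-(triethylsilyloxy)ethyl]-5-{(Z)-2-[(5S)-5-methyl-4-oxo-4,5-dihydrofuran-2-yl]prop-1-en-1-yl}-3-[(phenylsulfanyl)methyl]oxolan-2-one | c1ccccc1SCC1C(=O)O[C@H](/C=C(/C)C3=CC(=O)[C@H](C)O3)[C@H]1[C@H](O[Si](CC)(CC)CC)CI
F3 | step 14 | 8-O-triethylsilyl-13-(phenylsulfanyl)-11,13-dihydroatripliciolide | c1ccccc1SCC1C(=O)O[C@@H]2/C=C(/C)C3=CC(=O)[C@@](C)(C[C@@H](O[Si](CC)(CC)CC)[C@@H]12)O3
F4 | step 6 | (4S,5S)-4-[(tert-butyldimethylsilyloxy)acetyl]-5-[(Z)-2-iodoprop-1-en-1-yl]-3-methylideneoxolan-2-one | C=C1C(=O)O[C@H](/C=C(/C)I)[C@H]1C(=O)CO[Si](C)(C)C(C)(C)C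
F5 | step 16 | 13-(phenylsulfonyl)-11,13-dihydroatripliciolide 8-O-tiglate | O=S(=O)(CC1C(=O)O[C@@H]2/C=C(/C)C3=CC(=O)[C@@](C)(C[C@@H](OC(=O)/C(C)=C/C)[C@@H]12)O3)c1ccccc1
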